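The constant I want from these runs is a second-order one for the loss of Xp to Xb, and I reach it by counting where the turned Xa has gone.

the same everywhere: Xa 0.400 M

|  | Xb | time |
|---|---|---|
| delta | 0.800 M |  |
| gamma | 1.20 M |  |
| beta | 0.800 M | 22 h |

- delta run (time / h: [Xp] / M): 0.39: 0.0097; 1.2: 0.0321; 2.3: 0.0592; 3.6: 0.0938; 5.2: 0.1296; 6.9: 0.1629; 8.9: 0.1897; 11: 0.2038
- gamma run (time / h: [Xp] / M): 0.39: 0.0114; 1.2: 0.0318; 2.3: 0.0612; 3.6: 0.0901; 5.2: 0.1186; 6.9: 0.1393; 8.9: 0.1521; 11: 0.1519

(each reading ± 0.001 M)

1. order of the initial rate in [Xb], near the charge of the delta run, the rate being that where two percent of its Xa are Xp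
2. Xp in the beta run at 22 h, as a share of the Xa charged

- Overall: Xa + Xb -> Xp.
- Constant volume, constant temperature.
- An order is taken over about fifteen percent of the charge, up and down.

At 2.3 h the gamma run reads 1.03 times the delta run, and as a reading that gives me an order in [Xb] of 0.0819. With formation so close, I first treat both runs as making the same Xp, so that the gamma run, holding less Xp than the delta run at 11 h, has simply lost more. The logarithm of their ratio, divided by the extra [Xb] of 0.400 M and a mean age of 5.50 h, gives 0.134 L mol⁻¹ h⁻¹.

The beta run repeats the delta charge, so I take the delta readings for its first 11 h. With mean [Xp] near 0.102 M, mean [Xb] near 0.600 M and one Xb spent per Xp lost, 0.0899 M of Xp is lost, leaving 0.106 M of Xa. I let that Xa turn in the next 11.0 h while 0.0929 M more is lost, which ends at 54.3%.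

The weak link is equal formation. Putting the early ratio into the logarithm raises the constant to 0.149 L mol⁻¹ h⁻¹, the loss constant, Xp lost per hour per unit of [Xp][Xb]. The same chain then loses 0.100 M and 0.100 M, and I commit to 50.0%.

The forecast gives an order of 0.1 (−0.2 to 0.4) and 50% (40% to 56%), on its own grounds of “an Xb-accelerated catalyst death or a loss of product”.

The flask gives 47.1% and an order of 0.24, the gamma run's rate standing at 1.1 of the delta run's where the same amount has been made.

    Xa + Xb ⇌ Xi, settled at all times (10.10 L mol⁻¹)
    Xa + Xb → Xp (0.7668 L mol⁻¹ h⁻¹)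
    Xa + Xb + Xp → 2 Xp (6.048 L² mol⁻² h⁻¹)
    Xp + Xb → Xq (0.1663 L mol⁻¹ h⁻¹)

The beta run's gap between charge and Xp is 0.212 M. Counted wholly as Xq, it leaves [Xb] at 0.188 M, so my loss constant of 0.149 L mol⁻¹ h⁻¹, as read from the runs, puts the lifetime of Xp at an estimated 35.7 h there, against 5.60 h at the gamma charge.

(The data are calculated with made-up constants.)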